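Slowness can be read from the tail of a curve, so I start at the slow end of two earlier runs. They share their partner charge, and the new flask has less substrate than either.

| flask | substrate | partner | remark | time |
|---|---|---|---|---|
| Thursday's | 0.070 M | 0.050 M | run made earlier |  |
| Tuesday's | 0.11 M | 0.050 M | run made earlier |  |
| flask | 0.050 M | 0.0500 M |  | 2.5 min |

- Thursday's (time / min: target / %): 0.167: 45.7; 0.250: 52.7; 0.500: 57.3; 1.33: 52.6; 2.50: 41.8
- Tuesday's (time / min: target / %): 0.167: 46.5; 0.250: 54.0; 0.500: 59.1; 1.33: 51.3; 2.50: 41.9

(scatter of a reading: 0.5 percentage points)

- time, not beyond 2.5 min, at which the flask holds most target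
- the amount of target, in percent of the substrate charged, at that time
- earliest time at which at least nineteen twentieths of that best amount are there, in min
- latest time at which they still are, in min



I read the two tables row against row. At 0.500 min, Thursday's run reads 57.3% and Tuesday's 59.1%; at 2.50 min they read 41.8% and 41.9%. Percentages therefore change little with the substrate charge in these runs, and I carry them over to the flask. The third row is the highest reading in both runs, so I take its mean, 58.2%, as my best.

The last two rows are the slow part. Between them, Thursday's run falls at 0.196 min⁻¹ and Tuesday's at 0.173 min⁻¹, and that spread shows the scatter. Their mean gives 3.75 min for the late half-life, the time in which target falls by half on this falling stretch, the terminal half-life of the curve. I count back from the mean of the fourth row, 52.0%, to the threshold asked for, which on my best is 55.3%, and so I put the shut at 0.993 min.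

The forecast puts the best lower than mine, at 57.7% at 0.51 min, with the open at 0.29 min and the shut at 1 min; of that window it says: “reached near 0.29 min and lost near 1.0 min”.

The flask gives a best of 58.3% at 0.489 min, an open of 0.291 min and a shut of 0.912 min, so the forecast holds within its margins. The equations were hidden until now:

    substrate → intermediate (k = 0.0493 s⁻¹)
    intermediate → side product A (k = 0.00866 s⁻¹)
    substrate → target (k = 0.0851 s⁻¹)
    partner + intermediate → side product B (k = 3.13 L mol⁻¹ s⁻¹)
    target → over-reaction product (k = 0.00283 s⁻¹)
    partner → decomposed reagent (k = 0.0833 s⁻¹)

Up to 0.489 min, substrate goes to target and intermediate while partner decays and meets intermediate; by then substrate stands at 1.94%, partner at 4.50% of its own charge and side product B at 17.6%. Afterwards side product B ends at 18.5%, while target passes into over-reaction product, which climbs from 3.82% to 21.0% at 2.50 min. Counting 0.333 late half-lives from the flask's 52.3% at 1.25 min gives 41.5%, and the flask holds 42.3% at 2.50 min. A further 0.933 give 22.2%, and the flask left until 6.0 min holds 23.4% target.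

(The data were computed for substances that don't exist; scatter was added.)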